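**Strategy**

Atoms: lactone ring O1, C2 (C=O), C3 (bearing CH2OH), C4, C5; exocyclic C6; stereocentre C7. The (Z)-5-ylidenefuran-2(5H)-one ring is read as the cycloisomer of a (Z)-2-en-4-ynoic acid. In one flask a C3 phosphonate that carries the silyl-protected hydroxymethyl group meets an ynal that already holds the chain, both furans and C7: a Z-selective Horner–Wadsworth–Emmons olefination makes C3=C4, the ester is saponified in place, and AgNO3 adds O1 to C5 of the C5≡C6 alkyne (5-exo-dig), which also sets the Z exocyclic alkene. The ynal comes from a zirconium/zinc/palladium diene coupling of two short fragments; rhodium-catalysed conjugate alkynylation of crotonaldehyde sets C7.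

Key step: step 11

Remark (assumption): in step 5 the hand of the bisphosphine is taken to be the one that delivers the (S)-aldehyde; the sense of induction is to be confirmed by correlation before material is carried on.

**Route**

Step 1
Reactants: 1 3,4-dibromofuran; 2 furan-3-carbaldehyde
Product: 4 (4-bromofuran-3-yl)(furan-3-yl)methanol, via 4-bromo-3-furyllithium 3 (not isolated)
Conditions: n-BuLi (1.0 equiv), Et2O, −78 °C; then 2, −78 °C; then H2O
Reagents that add atoms: none
Why: Bromine–lithium exchange on one C–Br bond followed by 1,2-addition of the 3-furyllithium to the aldehyde, kept cold so that the anion does not isomerise to the 2-lithio species; the carbinol centre is racemic and is removed in step 2.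

Step 2
Reactants: 4 (4-bromofuran-3-yl)(furan-3-yl)methanol
Product: 5 3-bromo-4-(furan-3-ylmethyl)furan
Conditions: Et3SiH (3 equiv), CF3CO2H, CH2Cl2, −20 → 0 °C
Reagents that add atoms: none
Why: Ionic hydrogenation (silane deoxygenation) of a diheteroaryl carbinol, in which the bis(3-furyl)methyl cation is trapped by hydride, excess silane and low temperature being used to outrun Friedel–Crafts attack on the furans.

Step 3
Reactants: 6 pent-3-yn-1-ol
Product: 7 5-iodopent-2-yne
Conditions: I2, PPh3, imidazole, CH2Cl2, 0 °C → rt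
Reagents that add atoms: iodine, II
Why: Appel-type iodination, in which the alkoxyphosphonium formed from PPh3/I2 is displaced by iodide at the primary carbon (SN2) and the internal alkyne is inert.

Step 4
Reactants: 7 5-iodopent-2-yne; 5 3-bromo-4-(furan-3-ylmethyl)furan
Product: 9 3-(furan-3-ylmethyl)-4-(pent-3-yn-1-yl)furan, via pent-3-yn-1-ylzinc iodide 8 (not isolated)
Conditions: Zn dust, LiCl, THF, 40 °C; then 5, Pd(OAc)2 (2 mol %), SPhos (4 mol %), THF, 50 °C
Reagents that add atoms: none
Why: Negishi sp3–sp2 coupling, in which LiCl-assisted zinc insertion gives the primary alkylzinc iodide that transmetalates to the arylpalladium formed from the C–Br bond of 5, the bulky biaryl phosphine favouring reductive elimination over β-hydride elimination.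

Step 5
Reactants: 10 (E)-but-2-enal; 11 ethynyltri(propan-2-yl)silane
Product: 12 (3S)-3-methyl-5-[tri(propan-2-yl)silyl]pent-4-ynal
Conditions: [Rh(OAc)(C2H4)2]2 (2.5 mol %), (R)-DTBM-SEGPHOS (6 mol %), MeOH, 40 °C
Reagents that add atoms: none
Why: Rhodium-catalysed asymmetric conjugate alkynylation, in which an alkynylrhodium species adds 1,4 to the enal (the bulky silyl group suppressing alkyne dimerisation) and the chiral bisphosphine selects the enal face, so that C7 is set as (S) under catalyst control.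

Step 6
Reactants: 12 (3S)-3-methyl-5-[tri(propan-2-yl)silyl]pent-4-ynal
Product: 13 [(3S,5E)-6-iodo-3-methylhex-5-en-1-yn-1-yl]tri(propan-2-yl)silane
Conditions: CHI3, CrCl2, THF–1,4-dioxane, 0 °C → rt
Reagents that add atoms: iodoform, IC(I)I
Why: Takai olefination, in which the gem-dichromium species from CHI3 and CrCl2 adds to the aldehyde and eliminates to the (E)-iodoalkene, and the stereocentre, β to the carbonyl, is not touched.

Step 7
Reactants: 9 3-(furan-3-ylmethyl)-4-(pent-3-yn-1-yl)furan; 13 [(3S,5E)-6-iodo-3-methylhex-5-en-1-yn-1-yl]tri(propan-2-yl)silane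
Product: 16 [(3S,5E,7E)-10-[4-(furan-3-ylmethyl)furan-3-yl]-3,7-dimethyldeca-5,7-dien-1-yn-1-yl]tri(propan-2-yl)silane, via alkenylzirconocene chloride 14 (not isolated), via alkenylzinc chloride 15 (not isolated)
Conditions: 9, Cp2Zr(H)Cl, THF, 50 °C; then ZnCl2, 0 °C; then 13, Pd(PPh3)4 (5 mol %), THF, rt
Reagents that add atoms: none
Why: Hydrozirconation then Negishi coupling, in which syn addition of Zr–H, equilibrated so that zirconium sits on the less hindered methyl-bearing carbon, fixes the trisubstituted E alkene, and Zr-to-Zn transmetalation with palladium-catalysed alkenyl–alkenyl coupling proceeds with retention at both partners to give the (E,E)-diene, the silylalkyne being inert.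

Step 8
Reactants: 16 [(3S,5E,7E)-10-[4-(furan-3-ylmethyl)furan-3-yl]-3,7-dimethyldeca-5,7-dien-1-yn-1-yl]tri(propan-2-yl)silane
Product: 17 3-[(3E,5E,8S)-4,8-dimethyldeca-3,5-dien-9-yn-1-yl]-4-(furan-3-ylmethyl)furan
Conditions: Bu4NF, THF, 0 °C → rt
Reagents that add atoms: none
Why: Fluoride-induced protodesilylation of the alkynylsilane, which leaves the diene, the furans and the propargylic stereocentre untouched.

Step 9
Reactants: 17 3-[(3E,5E,8S)-4,8-dimethyldeca-3,5-dien-9-yn-1-yl]-4-(furan-3-ylmethyl)furan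
Product: 19 (4S,6E,8E)-11-[4-(furan-3-ylmethyl)furan-3-yl]-4,8-dimethylundeca-6,8-dien-2-ynal, via lithium acetylide 18 (not isolated)
Conditions: n-BuLi (1.05 equiv), THF, −78 °C; DMF, −78 → 0 °C; inverse quench into cold aq. KH2PO4
Reagents that add atoms: N,N-dimethylformamide, CN(C)C=O
Why: Formylation of a lithium acetylide with DMF, in which the acetylenic C–H is by far the most acidic site, the tetrahedral adduct is stable until the buffered inverse quench, and the ynal is released under near-neutral conditions that should neither isomerise it nor epimerise C7.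

Step 10
Reactants: 20 ethyl 2-[bis(2-methylphenoxy)phosphoryl]acetate; 21 (chloromethoxy)tri(propan-2-yl)silane
Product: 23 ethyl 2-[bis(2-methylphenoxy)phosphoryl]-3-{[tri(propan-2-yl)silyl]oxy}propanoate, via sodium phosphonoacetate enolate 22 (not isolated)
Conditions: NaH (1.0 equiv), THF, 0 °C; then 21, 0 °C → rt
Reagents that add atoms: none
Why: Alkylation of a stabilised phosphonoacetate enolate with an α-chloro ether (C-alkylation of the sodium chelate in THF), which installs the CH2O–Si unit in one step; the new centre is racemic and disappears in step 11.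

Step 11
Reactants: 19 (4S,6E,8E)-11-[4-(furan-3-ylmethyl)furan-3-yl]-4,8-dimethylundeca-6,8-dien-2-ynal; 23 ethyl 2-[bis(2-methylphenoxy)phosphoryl]-3-{[tri(propan-2-yl)silyl]oxy}propanoate
Product: 27 (5Z)-5-[(2S,4E,6E)-9-[4-(furan-3-ylmethyl)furan-3-yl]-2,6-dimethylnona-4,6-dien-1-ylidene]-3-({[tri(propan-2-yl)silyl]oxy}methyl)furan-2(5H)-one, via potassium phosphonate carbanion 24 (not isolated), via ethyl (Z)-enynoate 25 (not isolated), via (Z)-enynoic acid 26 (not isolated)
Conditions: 23, t-BuOK, THF, −78 °C; then 19, −78 → 0 °C; then LiOH, H2O–MeOH, 0 °C → rt; then AcOH (to pH 6), AgNO3 (10 mol %), rt, dark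
Reagents that add atoms: lithium hydroxide, [Li+].[OH-]
Why: Carbanion 24 adds to the aldehyde carbon C4 of 19 and, because the aryloxy groups make phosphorus electron-poor, the first-formed adduct collapses through the oxaphosphetane faster than it reverts, which should give the (Z)-enynoate 25 with the carboxyl group cis to the alkyne (C3=C4 formed); LiOH then unmasks carboxylic acid 26 and, after buffering, AgNO3 π-activates C5≡C6 so that the carboxylate oxygen attacks C5 anti to silver and protodeargentation releases the lactone (O1–C5 formed). The closest known reaction types are the Z-selective Horner–Wadsworth–Emmons olefination of aldehydes with α-substituted diaryl phosphonoacetates and the silver-catalysed cycloisomerisation of (Z)-2-en-4-ynoic acids to (Z)-5-ylidenebutenolides, here telescoped in one flask. The lactone ring closes 5-exo-dig. No new stereocentre is formed; the Z exocyclic C5=C6 geometry follows from anti oxymetalation and protodemetalation with retention, and C7 meets only a stabilised carbanion at −78 °C and aqueous LiOH, neither expected to remove its proton. The step needs Z over E in the olefination, secured by kinetic control with the diaryl phosphonate (any E acid cannot lactonise and is washed out with base), and 5-exo over 6-endo closure, favoured by silver and by the branched C7 that shields C6. The free hydroxyl is kept silylated so that the phosphonate cannot collapse to an acrylate.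

Step 12
Reactants: 27 (5Z)-5-[(2S,4E,6E)-9-[4-(furan-3-ylmethyl)furan-3-yl]-2,6-dimethylnona-4,6-dien-1-ylidene]-3-({[tri(propan-2-yl)silyl]oxy}methyl)furan-2(5H)-one
Product: 28 (5Z)-5-[(2S,4E,6E)-9-[4-(furan-3-ylmethyl)furan-3-yl]-2,6-dimethylnona-4,6-dien-1-ylidene]-3-(hydroxymethyl)furan-2(5H)-one
Conditions: HF·pyridine, pyridine, THF, 0 °C → rt
Reagents that add atoms: none
Why: Fluoride cleavage of the primary silyl ether with pyridine-buffered HF, conditions under which the ylidene butenolide, the furans and C7 (no base present) should survive.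

**Compound list**

1 | 3,4-dibromofuran | Brc1cocc1Br | starting material
2 | furan-3-carbaldehyde | O=Cc1ccoc1 | starting material
3 | 4-bromo-3-furyllithium | [Li]c1cocc1Br | intermediate
4 | (4-bromofuran-3-yl)(furan-3-yl)methanol (racemic) | OC(c1cocc1Br)c1ccoc1 | intermediate
5 | 3-bromo-4-(furan-3-ylmethyl)furan | Brc1cocc1Cc1ccoc1 | intermediate
6 | pent-3-yn-1-ol | CC#CCCO | starting material
7 | 5-iodopent-2-yne | CC#CCCI | intermediate
8 | pent-3-yn-1-ylzinc iodide | CC#CCC[Zn]I | intermediate
9 | 3-(furan-3-ylmethyl)-4-(pent-3-yn-1-yl)furan | CC#CCCc1cocc1Cc1ccoc1 | intermediate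
10 | (E)-but-2-enal | C/C=C/C=O | starting material
11 | ethynyltri(propan-2-yl)silane | C#C[Si](C(C)C)(C(C)C)C(C)C | starting material
12 | (3S)-3-methyl-5-[tri(propan-2-yl)silyl]pent-4-ynal | O=CC[C@H](C)C#C[Si](C(C)C)(C(C)C)C(C)C | intermediate
13 | [(3S,5E)-6-iodo-3-methylhex-5-en-1-yn-1-yl]tri(propan-2-yl)silane | I/C=C/C[C@H](C)C#C[Si](C(C)C)(C(C)C)C(C)C | intermediate
14 | chlorobis(cyclopentadienyl)[(2E)-5-[4-(furan-3-ylmethyl)furan-3-yl]pent-2-en-2-yl]zirconium | C/C(=C\CCc1cocc1Cc1ccoc1)[Zr](Cl)(C1C=CC=C1)C1C=CC=C1 | intermediate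
15 | chloro[(2E)-5-[4-(furan-3-ylmethyl)furan-3-yl]pent-2-en-2-yl]zinc | C/C(=C\CCc1cocc1Cc1ccoc1)[Zn]Cl | intermediate
16 | [(3S,5E,7E)-10-[4-(furan-3-ylmethyl)furan-3-yl]-3,7-dimethyldeca-5,7-dien-1-yn-1-yl]tri(propan-2-yl)silane | CC(/C=C/C[C@H](C)C#C[Si](C(C)C)(C(C)C)C(C)C)=C\CCc1cocc1Cc1ccoc1 | intermediate
17 | 3-[(3E,5E,8S)-4,8-dimethyldeca-3,5-dien-9-yn-1-yl]-4-(furan-3-ylmethyl)furan | CC(/C=C/C[C@H](C)C#C)=C\CCc1cocc1Cc1ccoc1 | intermediate
18 | lithium acetylide of 17 | CC(/C=C/C[C@H](C)C#C[Li])=C\CCc1cocc1Cc1ccoc1 | intermediate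
19 | (4S,6E,8E)-11-[4-(furan-3-ylmethyl)furan-3-yl]-4,8-dimethylundeca-6,8-dien-2-ynal | CC(/C=C/C[C@H](C)C#CC=O)=C\CCc1cocc1Cc1ccoc1 | intermediate
20 | ethyl 2-[bis(2-methylphenoxy)phosphoryl]acetate | CCOC(=O)CP(=O)(Oc1ccccc1C)Oc1ccccc1C | starting material
21 | (chloromethoxy)tri(propan-2-yl)silane | ClCO[Si](C(C)C)(C(C)C)C(C)C | starting material
22 | sodium enolate of 20 | CCOC(=O)[CH-]P(=O)(Oc1ccccc1C)Oc1ccccc1C.[Na+] | intermediate
23 | ethyl 2-[bis(2-methylphenoxy)phosphoryl]-3-{[tri(propan-2-yl)silyl]oxy}propanoate (racemic) | CCOC(=O)C(CO[Si](C(C)C)(C(C)C)C(C)C)P(=O)(Oc1ccccc1C)Oc1ccccc1C | intermediate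
24 | potassium carbanion of 23 | CCOC(=O)[C-](CO[Si](C(C)C)(C(C)C)C(C)C)P(=O)(Oc1ccccc1C)Oc1ccccc1C.[K+] | intermediate
25 | ethyl (2Z,6S,8E,10E)-13-[4-(furan-3-ylmethyl)furan-3-yl]-6,10-dimethyl-2-({[tri(propan-2-yl)silyl]oxy}methyl)trideca-2,8,10-trien-4-ynoate | CC(/C=C/C[C@H](C)C#C/C=C(/CO[Si](C(C)C)(C(C)C)C(C)C)C(=O)OCC)=C\CCc1cocc1Cc1ccoc1 | intermediate
26 | (2Z,6S,8E,10E)-13-[4-(furan-3-ylmethyl)furan-3-yl]-6,10-dimethyl-2-({[tri(propan-2-yl)silyl]oxy}methyl)trideca-2,8,10-trien-4-ynoic acid (formed as its lithium salt, set free by AcOH) | CC(/C=C/C[C@H](C)C#C/C=C(/CO[Si](C(C)C)(C(C)C)C(C)C)C(=O)O)=C\CCc1cocc1Cc1ccoc1 | intermediate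
27 | (5Z)-5-[(2S,4E,6E)-9-[4-(furan-3-ylmethyl)furan-3-yl]-2,6-dimethylnona-4,6-dien-1-ylidene]-3-({[tri(propan-2-yl)silyl]oxy}methyl)furan-2(5H)-one | CC(/C=C/C[C@H](C)/C=C1/C=C(CO[Si](C(C)C)(C(C)C)C(C)C)C(=O)O1)=C\CCc1cocc1Cc1ccoc1 | intermediate
28 | (5Z)-5-[(2S,4E,6E)-9-[4-(furan-3-ylmethyl)furan-3-yl]-2,6-dimethylnona-4,6-dien-1-ylidene]-3-(hydroxymethyl)furan-2(5H)-one | CC(/C=C/C[C@H](C)/C=C1/C=C(CO)C(=O)O1)=C\CCc1cocc1Cc1ccoc1 | target

**Count and risks**

Total step count: 12. Longest linear sequence: 8 steps (steps 1, 2, 4, 7, 8, 9, 11, 12).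

Step 11 (key step). What may go wrong: erosion of Z-selectivity in the olefination, loss of silanolate from carbanion 24 by β-elimination before it meets the aldehyde, or 6-endo closure to a 2-pyranone in the silver stage. The fallback sets out from ynal 19 and comes back at target 28; it needs neither alkene-geometry control nor a protecting group. A DABCO-catalysed Morita–Baylis–Hillman reaction of 19 with methyl acrylate would form the C3–C4 bond and give the allylic alcohol methyl (6S,8E,10E)-13-[4-(furan-3-ylmethyl)furan-3-yl]-3-hydroxy-6,10-dimethyl-2-methylidenetrideca-8,10-dien-4-ynoate F1 as both carbinol epimers. LiOH would give the corresponding acid F2, and AgNO3-catalysed 5-exo-dig lactonisation would give the 4-hydroxy-3-methylidene-5-ylidene lactone F3. Dilute aqueous acid (TsOH, THF–H2O) would then ionise the C4 hydroxyl to a ring-delocalised allyl cation, and capture by water at the exocyclic methylene terminus would give the fully conjugated isomer 28.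

Step 10. What may go wrong: O- instead of C-alkylation of the enolate, double alkylation, or retro-Michael loss of silanolate from the product anion followed by Michael addition of a second enolate. The fallback sets out from 20 (and 19) and comes back at 28; the hydroxymethyl carbon is introduced last by cross-coupling. Bromination of the sodium enolate of 20 with Br2 would give ethyl 2-[bis(2-methylphenoxy)phosphoryl]-2-bromoacetate F4. Olefination of 19 with F4 (t-BuOK, THF, −78 °C) would give the ethyl (2E)-2-bromo-enynoate F5, in which the carboxyl group is again cis to the alkyne. LiOH would give the acid F6 and AgNO3 the 3-bromo-5-ylidenebutenolide F7. Stille coupling of F7 with (tributylstannyl)methanol (Pd(PPh3)4, 1,4-dioxane, 80 °C) would install CH2OH and give 28.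

Step 5. What may go wrong: low enantioselection with the small β-methyl group, alkyne dimerisation, or acetalisation of the enal in methanol. The fallback sets out from 11 and comes back at 12; the stereocentre comes from a catalyst-controlled ketone reduction followed by SN2 inversion. Acylation of lithiated 11 with N-methoxy-N-methylacetamide would give 4-[tri(propan-2-yl)silyl]but-3-yn-2-one F8. Noyori transfer hydrogenation ([RuCl(p-cymene)(TsDPEN)] of the hand that gives the (S)-alcohol, i-PrOH) would give (2S)-4-[tri(propan-2-yl)silyl]but-3-yn-2-ol F9, and MsCl/Et3N its methanesulfonate F10. Sodium dimethyl malonate in DMF would displace the mesylate with inversion (the silyl group blocks SN2′ attack) to give dimethyl 2-[(2S)-4-[tri(propan-2-yl)silyl]but-3-yn-2-yl]propanedioate F11. Krapcho demethoxycarbonylation (LiCl, wet DMSO, 150 °C) would give methyl (3S)-3-methyl-5-[tri(propan-2-yl)silyl]pent-4-ynoate F12, and DIBAL-H at −78 °C would give aldehyde 12.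

Further compounds

F1 | step 11 | methyl (6S,8E,10E)-13-[4-(furan-3-ylmethyl)furan-3-yl]-3-hydroxy-6,10-dimethyl-2-methylidenetrideca-8,10-dien-4-ynoate | CC(/C=C/C[C@H](C)C#CC(O)C(=C)C(=O)OC)=C\CCc1cocc1Cc1ccoc1
F2 | step 11 | (6S,8E,10E)-13-[4-(furan-3-ylmethyl)furan-3-yl]-3-hydroxy-6,10-dimethyl-2-methylidenetrideca-8,10-dien-4-ynoic acid | CC(/C=C/C[C@H](C)C#CC(O)C(=C)C(=O)O)=C\CCc1cocc1Cc1ccoc1
F3 | step 11 | (5Z)-5-[(2S,4E,6E)-9-[4-(furan-3-ylmethyl)furan-3-yl]-2,6-dimethylnona-4,6-dien-1-ylidene]-4-hydroxy-3-methylideneoxolan-2-one | CC(/C=C/C[C@H](C)/C=C1/C(O)C(=C)C(=O)O1)=C\CCc1cocc1Cc1ccoc1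
F4 | step 10 | ethyl 2-[bis(2-methylphenoxy)phosphoryl]-2-bromoacetate | CCOC(=O)C(Br)P(=O)(Oc1ccccc1C)Oc1ccccc1C
F5 | step 10 | ethyl (2E,6S,8E,10E)-2-bromo-13-[4-(furan-3-ylmethyl)furan-3-yl]-6,10-dimethyltrideca-2,8,10-trien-4-ynoate | CC(/C=C/C[C@H](C)C#C/C=C(/Br)C(=O)OCC)=C\CCc1cocc1Cc1ccoc1
F6 | step 10 | (2E,6S,8E,10E)-2-bromo-13-[4-(furan-3-ylmethyl)furan-3-yl]-6,10-dimethyltrideca-2,8,10-trien-4-ynoic acid | CC(/C=C/C[C@H](C)C#C/C=C(/Br)C(=O)O)=C\CCc1cocc1Cc1ccoc1
F7 | step 10 | (5Z)-3-bromo-5-[(2S,4E,6E)-9-[4-(furan-3-ylmethyl)furan-3-yl]-2,6-dimethylnona-4,6-dien-1-ylidene]furan-2(5H)-one | CC(/C=C/C[C@H](C)/C=C1/C=C(Br)C(=O)O1)=C\CCc1cocc1Cc1ccoc1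
F8 | step 5 | 4-[tri(propan-2-yl)silyl]but-3-yn-2-one | CC(=O)C#C[Si](C(C)C)(C(C)C)C(C)C
F9 | step 5 | (2S)-4-[tri(propan-2-yl)silyl]but-3-yn-2-ol | C[C@H](O)C#C[Si](C(C)C)(C(C)C)C(C)C
F10 | step 5 | (2S)-4-[tri(propan-2-yl)silyl]but-3-yn-2-yl methanesulfonate | C[C@H](OS(C)(=O)=O)C#C[Si](C(C)C)(C(C)C)C(C)C
F11 | step 5 | dimethyl 2-[(2S)-4-[tri(propan-2-yl)silyl]but-3-yn-2-yl]propanedioate | COC(=O)C(C(=O)OC)[C@H](C)C#C[Si](C(C)C)(C(C)C)C(C)C
F12 | step 5 | methyl (3S)-3-methyl-5-[tri(propan-2-yl)silyl]pent-4-ynoate | COC(=O)C[C@H](C)C#C[Si](C(C)C)(C(C)C)C(C)C
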